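**Retrosynthetic overview**

1. Cembrane numbering is used throughout: C1 carries the isopropyl group, C3–C4 is the oxirane (C4 carries CH3), C6 and C13 carry OAc, C8 and C12 carry CO2Me (C19, C20). The target is the C13 acetate of a 14-membered hydroxy enoate.
2. The carbocycle is opened at C12–C13. In the forward sense, a copper hydride reductive aldol macrocyclization of an acyclic ynoate aldehyde should form this bond, the C13 stereocentre and the (Z)-C11=C12 enoate in one operation.
3. Enabling feature: the C11≡C12–CO2Me ynoate. Hydride delivery to C11 turns C12 into a copper allenolate 13 atoms from the C13 aldehyde, on a chain stiffened by the C1=C2 alkene, the trans C3–C4 oxirane and the (Z)-C7=C8 enoate.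
4. The chain is cut at C7=C8 (Z-selective Still–Gennari olefination of an α-acetoxy aldehyde with an ynoate phosphonate). The aldehyde half comes from a glycidyl ether (C6) by alkynylation, carboalumination (C3=C4), Sharpless epoxidation (C3, C4) and a Still–Wittig [2,3] shift (C1=C2, C13–C14).
5. Ring order: oxirane first (step 6), 14-membered carbocycle last (step 18).

Key step: step 18

Assumption (availability): (R)-4-methoxybenzyl glycidyl ether and 2-bromo-3-methylbut-1-ene are taken as catalogue compounds; each is otherwise one known step from (S)-glycidol and from 3-methylbut-1-yne.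

**Route**

Step 1
Reactants: 1 methyl 2-[bis(2,2,2-trifluoroethoxy)phosphoryl]acetate; 2 4-bromobut-1-yne
Product: 3 methyl 2-[bis(2,2,2-trifluoroethoxy)phosphoryl]hex-5-ynoate (racemic)
Conditions: NaH, NaI (cat.), DMSO, rt
Reagents that add atoms: none
Why: SN2 C-alkylation of the sodium phosphonoacetate carbanion by the primary bromide (iodide catalysis) should attach the C9–C11 unit to the future C8; the new centre is racemic and becomes sp2 in step 15.

Step 2
Reactants: 3 methyl 2-[bis(2,2,2-trifluoroethoxy)phosphoryl]hex-5-ynoate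
Product: 4 dimethyl 6-[bis(2,2,2-trifluoroethoxy)phosphoryl]hept-2-ynedioate (racemic)
Conditions: PdCl2 (5 mol %), CuCl2 (2.2 equiv), NaOAc (2.2 equiv), CO (1 atm), MeOH, rt
Reagents that add atoms: carbon monoxide ([C-]#[O+]); methanol (CO)
Why: Palladium-catalysed oxidative methoxycarbonylation of a terminal alkyne (alkynylpalladium, CO insertion, methanolysis, CuCl2 reoxidising zerovalent palladium) should give the C11≡C12–CO2Me ynoate without strong base, so the acidic phosphonoacetate C–H is left alone; no stereocentre is formed.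

Step 3
Reactants: 5 (R)-2-{[(4-methoxybenzyl)oxy]methyl}oxirane
Product: 6 (R)-1-[(4-methoxybenzyl)oxy]pent-4-yn-2-ol
Conditions: LiC≡CH·H2NCH2CH2NH2, DMSO, 0 °C → rt; H2O work-up
Reagents that add atoms: lithium acetylide–ethylenediamine complex ([Li]C#C.NCCN)
Why: SN2 opening of the terminal epoxide at its CH2 carbon by the acetylide should give the homopropargylic alcohol and leaves the C6 centre of 5 untouched (R retained).

Step 4
Reactants: 6 (R)-1-[(4-methoxybenzyl)oxy]pent-4-yn-2-ol
Product: 7 (R)-triethyl({1-[(4-methoxybenzyl)oxy]pent-4-yn-2-yl}oxy)silane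
Conditions: Et3SiCl, imidazole, CH2Cl2, 0 °C
Reagents that add atoms: chlorotriethylsilane (CC[Si](Cl)(CC)CC)
Why: Standard silylation of the secondary alcohol; the triethylsilyl ether is chosen because it can later be removed selectively next to a primary tert-butyldiphenylsilyl ether.

Step 5
Reactants: 7 (R)-triethyl({1-[(4-methoxybenzyl)oxy]pent-4-yn-2-yl}oxy)silane
Product: 10 (R,E)-6-[(4-methoxybenzyl)oxy]-3-methyl-5-[(triethylsilyl)oxy]hex-2-en-1-ol, via alkenyldimethylalane 8 (not isolated), via lithium alkenylaluminate 9 (not isolated)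
Conditions: Me3Al (2 equiv), Cp2ZrCl2 (0.2 equiv), CH2Cl2, 0 °C → rt; then n-BuLi, THF, −78 °C; (CH2O)n, −78 °C → rt; H2O work-up
Reagents that add atoms: trimethylaluminium (C[Al](C)C); paraformaldehyde (as formaldehyde, C=O)
Why: Negishi zirconium-catalysed syn-carboalumination places methyl on the internal and aluminium on the terminal alkyne carbon, and hydroxymethylation of the aluminate with retention should give the (E)-trisubstituted C3=C4 allylic alcohol.

Step 6
Reactants: 10 (R,E)-6-[(4-methoxybenzyl)oxy]-3-methyl-5-[(triethylsilyl)oxy]hex-2-en-1-ol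
Product: 11 [(2S,3S)-3-{(R)-3-[(4-methoxybenzyl)oxy]-2-[(triethylsilyl)oxy]propyl}-3-methyloxiran-2-yl]methanol
Conditions: Ti(OiPr)4 (10 mol %), L-(+)-diethyl tartrate (12 mol %), t-BuOOH, 4 Å MS, CH2Cl2, −20 °C
Reagents that add atoms: tert-butyl hydroperoxide (CC(C)(C)OO)
Why: Sharpless asymmetric epoxidation of the (E)-3-methyl allylic alcohol with L-(+)-tartrate should deliver oxygen to the face that gives the (2S,3S)-epoxy alcohol (reagent control, as for geraniol), setting C3 and C4 of the target as 3S,4S.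

Step 7
Reactants: 11 [(2S,3S)-3-{(R)-3-[(4-methoxybenzyl)oxy]-2-[(triethylsilyl)oxy]propyl}-3-methyloxiran-2-yl]methanol
Product: 12 (2R,3S)-3-{(R)-3-[(4-methoxybenzyl)oxy]-2-[(triethylsilyl)oxy]propyl}-3-methyloxirane-2-carbaldehyde
Conditions: Dess–Martin periodinane, NaHCO3, CH2Cl2, 0 °C → rt
Reagents that add atoms: none
Why: Dess–Martin oxidation under bicarbonate buffer should convert the primary epoxy alcohol into the α,β-epoxy aldehyde without opening the oxirane or epimerising C3 (the descriptor changes only because CHO outranks C4).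

Step 8
Reactants: 12 (2R,3S)-epoxy aldehyde; 13 2-bromo-3-methylbut-1-ene
Product: 15 1-[(2S,3S)-3-{(R)-3-[(4-methoxybenzyl)oxy]-2-[(triethylsilyl)oxy]propyl}-3-methyloxiran-2-yl]-3-methyl-2-methylidenebutan-1-ol (both carbinol epimers), via alkenylmagnesium bromide 14 (not isolated)
Conditions: 13, Mg, THF, rt; then 12, THF, −78 °C; H2O work-up
Reagents that add atoms: none
Why: 1,2-Addition of the alkenyl Grignard reagent to the aldehyde should give the 2-isopropyl allylic alcohol; the new carbinol centre (C2) forms as a mixture, which is harmless because it becomes sp2 in step 10.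

Step 9
Reactants: 15 epoxy allylic alcohol (both carbinol epimers)
Product: 16 tributyl(stannyl)methyl ether of 15
Conditions: KH, Bu3SnCH2I, THF, 0 °C → rt
Reagents that add atoms: tributyl(iodomethyl)stannane (CCCC[Sn](CI)(CCCC)CCCC)
Why: Williamson O-alkylation of the potassium alkoxide with the iodomethylstannane should give the stannylmethyl ether needed for the Still–Wittig rearrangement; aprotic conditions suppress Payne migration of the oxirane.

Step 10
Reactants: 16 stannylmethyl ether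
Product: 19 tert-butyl{[(E)-4-[(2S,3S)-3-{(R)-3-[(4-methoxybenzyl)oxy]-2-[(triethylsilyl)oxy]propyl}-3-methyloxiran-2-yl]-3-(propan-2-yl)but-3-en-1-yl]oxy}diphenylsilane, via lithiomethyl ether 17 (not isolated), via lithium alkoxide 18 (not isolated)
Conditions: n-BuLi, THF, −78 °C; then t-BuPh2SiCl, imidazole, DMF, −78 °C → rt
Reagents that add atoms: tert-butyl(chloro)diphenylsilane (CC(C)(C)[Si](Cl)(c1ccccc1)c1ccccc1)
Why: Tin–lithium exchange gives an α-alkoxymethyllithium that should undergo the Still–Wittig [2,3]-sigmatropic shift onto the terminal methylene, forming C13–C14 and the C1=C2 alkene with the oxiranyl group cis to the new CH2CH2O chain, because the 2-isopropyl group forces the carbinol substituent pseudoaxial in the envelope transition state (1,2-allylic strain); the lithium alkoxide is silylated in the same flask.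

Step 11
Reactants: 19 bis-silyl ether
Product: 20 (R)-1-[(2S,3S)-3-{(E)-4-[(tert-butyldiphenylsilyl)oxy]-2-(propan-2-yl)but-1-en-1-yl}-2-methyloxiran-2-yl]-3-[(4-methoxybenzyl)oxy]propan-2-ol
Conditions: HF·pyridine, pyridine, THF, 0 °C
Reagents that add atoms: none
Why: Buffered fluoride should cleave the secondary triethylsilyl ether much faster than the primary tert-butyldiphenylsilyl ether (selective desilylation) and is mild enough for the vinyl oxirane.

Step 12
Reactants: 20 secondary alcohol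
Product: 21 (R)-1-[(2S,3S)-3-{(E)-4-[(tert-butyldiphenylsilyl)oxy]-2-(propan-2-yl)but-1-en-1-yl}-2-methyloxiran-2-yl]-3-[(4-methoxybenzyl)oxy]propan-2-yl acetate
Conditions: Ac2O, pyridine, DMAP (cat.), CH2Cl2, 0 °C → rt
Reagents that add atoms: acetic anhydride (CC(=O)OC(C)=O)
Why: DMAP-catalysed acylation installs the C6 acetate of the target before the C7=C8 enoate exists, because a free C6 hydroxyl cis to the C19 ester would lactonise to a butenolide.

Step 13
Reactants: 21 acetate
Product: 22 (R)-1-[(2S,3S)-3-{(E)-4-[(tert-butyldiphenylsilyl)oxy]-2-(propan-2-yl)but-1-en-1-yl}-2-methyloxiran-2-yl]-3-hydroxypropan-2-yl acetate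
Conditions: DDQ, CH2Cl2/pH 7 buffer, 0 °C
Reagents that add atoms: none
Why: Oxidative cleavage of the 4-methoxybenzyl ether by DDQ (hydride abstraction, hydrolysis of the oxocarbenium ion) under neutral buffer should free the C7 alcohol without acetyl migration or oxirane opening.

Step 14
Reactants: 22 primary alcohol
Product: 23 (R)-1-[(2S,3S)-3-{(E)-4-[(tert-butyldiphenylsilyl)oxy]-2-(propan-2-yl)but-1-en-1-yl}-2-methyloxiran-2-yl]-3-oxopropan-2-yl acetate
Conditions: Dess–Martin periodinane, NaHCO3, CH2Cl2, 0 °C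
Reagents that add atoms: none
Why: Dess–Martin oxidation under buffer should give the α-acetoxy aldehyde without epimerising C6; it is used directly.

Step 15
Reactants: 23 α-acetoxy aldehyde; 4 dimethyl 6-[bis(2,2,2-trifluoroethoxy)phosphoryl]hept-2-ynedioate
Product: 24 dimethyl (Z)-6-{(R)-2-acetoxy-3-[(2S,3S)-3-{(E)-4-[(tert-butyldiphenylsilyl)oxy]-2-(propan-2-yl)but-1-en-1-yl}-2-methyloxiran-2-yl]propylidene}hept-2-ynedioate
Conditions: 4, KN(SiMe3)2, 18-crown-6, THF, −78 °C; then 23, −78 °C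
Reagents that add atoms: none
Why: Still–Gennari variant of the Horner–Wadsworth–Emmons olefination: the trifluoroethyl phosphonate under dissociating conditions should collapse kinetically to the (Z)-trisubstituted enoate with CO2Me cis to C6, and the cold, weakly basic phosphonate anion spares the α-acetoxy centre and the ynoate.

Step 16
Reactants: 24 silyl ether
Product: 25 dimethyl (Z)-6-{(R)-2-acetoxy-3-[(2S,3S)-3-{(E)-4-hydroxy-2-(propan-2-yl)but-1-en-1-yl}-2-methyloxiran-2-yl]propylidene}hept-2-ynedioate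
Conditions: HF·pyridine, pyridine, THF, 0 °C → rt
Reagents that add atoms: none
Why: Fluoride-mediated desilylation of the primary silyl ether under pyridine buffer should liberate the C13 alcohol while the acetate, both esters, the ynoate and the vinyl oxirane survive.

Step 17
Reactants: 25 primary alcohol
Product: 26 dimethyl (Z)-6-{(R)-2-acetoxy-3-[(2S,3S)-2-methyl-3-{(E)-4-oxo-2-(propan-2-yl)but-1-en-1-yl}oxiran-2-yl]propylidene}hept-2-ynedioate
Conditions: Dess–Martin periodinane, NaHCO3, CH2Cl2, 0 °C; used at once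
Reagents that add atoms: none
Why: Dess–Martin oxidation under buffer should give the β,γ-unsaturated aldehyde under non-basic conditions, so that the C1=C2 alkene does not move into conjugation and the vinyl oxirane is not opened; the aldehyde is not stored.

Step 18
Reactants: 26 ynoate aldehyde
Product: 28 dimethyl (3S,4S,6R,13R,1E,7Z,11Z)-6-acetoxy-3,4-epoxy-13-hydroxycembra-1,7,11-triene-19,20-dioate, via phenylsilyl ether 27 (not isolated)
Conditions: CuF(PPh3)3·2MeOH (10 mol %), DTBM-SEGPHOS (11 mol %, the antipode that gives 13R), PhSiH3 (1.5 equiv), toluene, −40 °C, 26 added by syringe pump (final 2 mM); then NH4F, MeOH, 0 °C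
Reagents that add atoms: none
Why: Proposed new method: a bisphosphine-ligated monovalent copper hydride should add hydride to C11 of the ynoate (conjugate hydrocupration), giving a copper allenolate nucleophilic at C12 that adds through a closed, copper-chelated transition state to the C13 aldehyde, and Si–H/Cu–O exchange with the silane then releases silyl ether 27 and regenerates the hydride. The closest known reaction types are the [(Ph3P)CuH]6-induced reductive aldol cyclization of alkynones (five- and six-membered rings), the copper-catalysed enantioselective reductive aldol addition of acrylates to aldehydes and the hydroalumination–aldol synthesis of (Z)-2-(1-hydroxyalkyl)alk-2-enoates from ynoates; new here are the ynoate–aldehyde pairing and the ring size. The 14-membered carbocycle is closed by a 14-exo-trig (enolexo) aldol addition at pseudo-high dilution, the 13-atom tether being stiffened by the C1=C2 alkene, the trans-oxirane and the (Z)-C7=C8 enoate. The C11=C12 geometry follows from attack on C12 in the plane of the allenyl terminus from the side of H11, anti to C10, which puts CO2Me cis to C10 and gives the ring-trans alkene that a 14-membered ring accommodates; C13 is set by the chiral ligand (catalyst control, Si-face delivery to the aldehyde giving 13R), the antipode being chosen by screening because the resident centres are remote. The step needs chemoselectivity for the ynoate over the aldehyde, the trisubstituted C7=C8 enoate, the allylic acetate and the vinyl oxirane, which rests on the much higher electrophilicity of the ynoate toward Cu–H and on low temperature, and it needs C- rather than O-attack of the allenolate, which is normal for copper enolates toward aldehydes. Fluoride work-up cleaves 27 to alcohol 28.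

Step 19
Reactants: 28 macrocyclic alcohol
Product: 29 dimethyl (3S,4S,6R,13R,1E,7Z,11Z)-6,13-diacetoxy-3,4-epoxycembra-1,7,11-triene-19,20-dioate (CNP0359666.2)
Conditions: Ac2O, pyridine, DMAP (cat.), CH2Cl2, 0 °C
Reagents that add atoms: acetic anhydride (CC(=O)OC(C)=O)
Why: DMAP-catalysed acylation of the secondary allylic alcohol at 0 °C should give the C13 acetate without allylic transposition, completing the target.

**Compound list**

1 | methyl 2-[bis(2,2,2-trifluoroethoxy)phosphoryl]acetate | COC(=O)CP(=O)(OCC(F)(F)F)OCC(F)(F)F | starting material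
2 | 4-bromobut-1-yne | C#CCCBr | starting material
3 | methyl 2-[bis(2,2,2-trifluoroethoxy)phosphoryl]hex-5-ynoate (racemic) | COC(=O)C(CCC#C)P(=O)(OCC(F)(F)F)OCC(F)(F)F | intermediate
4 | dimethyl 6-[bis(2,2,2-trifluoroethoxy)phosphoryl]hept-2-ynedioate (racemic) | COC(=O)C#CCCC(C(=O)OC)P(=O)(OCC(F)(F)F)OCC(F)(F)F | intermediate
5 | (R)-2-{[(4-methoxybenzyl)oxy]methyl}oxirane | C1[C@@H](O1)COCc2ccc(OC)cc2 | starting material
6 | (R)-1-[(4-methoxybenzyl)oxy]pent-4-yn-2-ol | C#CC[C@@H](O)COCc1ccc(OC)cc1 | intermediate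
7 | (R)-triethyl({1-[(4-methoxybenzyl)oxy]pent-4-yn-2-yl}oxy)silane | C#CC[C@@H](O[Si](CC)(CC)CC)COCc1ccc(OC)cc1 | intermediate
8 | dimethyl{(R,E)-5-[(4-methoxybenzyl)oxy]-2-methyl-4-[(triethylsilyl)oxy]pent-1-en-1-yl}alane | C[Al](C)/C=C(\C)C[C@@H](O[Si](CC)(CC)CC)COCc1ccc(OC)cc1 | intermediate
9 | lithium butyl(dimethyl){(R,E)-5-[(4-methoxybenzyl)oxy]-2-methyl-4-[(triethylsilyl)oxy]pent-1-en-1-yl}aluminate | [Li+].CCCC[Al-](C)(C)/C=C(\C)C[C@@H](O[Si](CC)(CC)CC)COCc1ccc(OC)cc1 | intermediate
10 | (R,E)-6-[(4-methoxybenzyl)oxy]-3-methyl-5-[(triethylsilyl)oxy]hex-2-en-1-ol | OC/C=C(\C)C[C@@H](O[Si](CC)(CC)CC)COCc1ccc(OC)cc1 | intermediate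
11 | [(2S,3S)-3-{(R)-3-[(4-methoxybenzyl)oxy]-2-[(triethylsilyl)oxy]propyl}-3-methyloxiran-2-yl]methanol | OC[C@@H]1O[C@@]1(C)C[C@@H](O[Si](CC)(CC)CC)COCc2ccc(OC)cc2 | intermediate
12 | (2R,3S)-3-{(R)-3-[(4-methoxybenzyl)oxy]-2-[(triethylsilyl)oxy]propyl}-3-methyloxirane-2-carbaldehyde | O=C[C@@H]1O[C@@]1(C)C[C@@H](O[Si](CC)(CC)CC)COCc2ccc(OC)cc2 | intermediate
13 | 2-bromo-3-methylbut-1-ene | C=C(Br)C(C)C | starting material
14 | (3-methylbut-1-en-2-yl)magnesium bromide | C=C([Mg]Br)C(C)C | intermediate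
15 | 1-[(2S,3S)-3-{(R)-3-[(4-methoxybenzyl)oxy]-2-[(triethylsilyl)oxy]propyl}-3-methyloxiran-2-yl]-3-methyl-2-methylidenebutan-1-ol (both C1 epimers) | C=C(C(C)C)C(O)[C@@H]1O[C@@]1(C)C[C@@H](O[Si](CC)(CC)CC)COCc2ccc(OC)cc2 | intermediate
16 | tributyl[({1-[(2S,3S)-3-{(R)-3-[(4-methoxybenzyl)oxy]-2-[(triethylsilyl)oxy]propyl}-3-methyloxiran-2-yl]-3-methyl-2-methylidenebutyl}oxy)methyl]stannane (both epimers) | C=C(C(C)C)C(OC[Sn](CCCC)(CCCC)CCCC)[C@@H]1O[C@@]1(C)C[C@@H](O[Si](CC)(CC)CC)COCc2ccc(OC)cc2 | intermediate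
17 | [({1-[(2S,3S)-3-{(R)-3-[(4-methoxybenzyl)oxy]-2-[(triethylsilyl)oxy]propyl}-3-methyloxiran-2-yl]-3-methyl-2-methylidenebutyl}oxy)methyl]lithium | C=C(C(C)C)C(OC[Li])[C@@H]1O[C@@]1(C)C[C@@H](O[Si](CC)(CC)CC)COCc2ccc(OC)cc2 | intermediate
18 | lithium (E)-4-[(2S,3S)-3-{(R)-3-[(4-methoxybenzyl)oxy]-2-[(triethylsilyl)oxy]propyl}-3-methyloxiran-2-yl]-3-(propan-2-yl)but-3-en-1-olate | [Li]OCC/C(C(C)C)=C\[C@@H]1O[C@@]1(C)C[C@@H](O[Si](CC)(CC)CC)COCc2ccc(OC)cc2 | intermediate
19 | tert-butyl{[(E)-4-[(2S,3S)-3-{(R)-3-[(4-methoxybenzyl)oxy]-2-[(triethylsilyl)oxy]propyl}-3-methyloxiran-2-yl]-3-(propan-2-yl)but-3-en-1-yl]oxy}diphenylsilane | CC(C)(C)[Si](c1ccccc1)(c1ccccc1)OCC/C(C(C)C)=C\[C@@H]2O[C@@]2(C)C[C@@H](O[Si](CC)(CC)CC)COCc3ccc(OC)cc3 | intermediate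
20 | (R)-1-[(2S,3S)-3-{(E)-4-[(tert-butyldiphenylsilyl)oxy]-2-(propan-2-yl)but-1-en-1-yl}-2-methyloxiran-2-yl]-3-[(4-methoxybenzyl)oxy]propan-2-ol | CC(C)(C)[Si](c1ccccc1)(c1ccccc1)OCC/C(C(C)C)=C\[C@@H]2O[C@@]2(C)C[C@@H](O)COCc3ccc(OC)cc3 | intermediate
21 | (R)-1-[(2S,3S)-3-{(E)-4-[(tert-butyldiphenylsilyl)oxy]-2-(propan-2-yl)but-1-en-1-yl}-2-methyloxiran-2-yl]-3-[(4-methoxybenzyl)oxy]propan-2-yl acetate | CC(C)(C)[Si](c1ccccc1)(c1ccccc1)OCC/C(C(C)C)=C\[C@@H]2O[C@@]2(C)C[C@@H](OC(C)=O)COCc3ccc(OC)cc3 | intermediate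
22 | (R)-1-[(2S,3S)-3-{(E)-4-[(tert-butyldiphenylsilyl)oxy]-2-(propan-2-yl)but-1-en-1-yl}-2-methyloxiran-2-yl]-3-hydroxypropan-2-yl acetate | CC(C)(C)[Si](c1ccccc1)(c1ccccc1)OCC/C(C(C)C)=C\[C@@H]2O[C@@]2(C)C[C@@H](OC(C)=O)CO | intermediate
23 | (R)-1-[(2S,3S)-3-{(E)-4-[(tert-butyldiphenylsilyl)oxy]-2-(propan-2-yl)but-1-en-1-yl}-2-methyloxiran-2-yl]-3-oxopropan-2-yl acetate | CC(C)(C)[Si](c1ccccc1)(c1ccccc1)OCC/C(C(C)C)=C\[C@@H]2O[C@@]2(C)C[C@@H](OC(C)=O)C=O | intermediate
24 | dimethyl (Z)-6-{(R)-2-acetoxy-3-[(2S,3S)-3-{(E)-4-[(tert-butyldiphenylsilyl)oxy]-2-(propan-2-yl)but-1-en-1-yl}-2-methyloxiran-2-yl]propylidene}hept-2-ynedioate | CC(C)(C)[Si](c1ccccc1)(c1ccccc1)OCC/C(C(C)C)=C\[C@@H]2O[C@@]2(C)C[C@@H](OC(C)=O)/C=C(/CCC#CC(=O)OC)C(=O)OC | intermediate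
25 | dimethyl (Z)-6-{(R)-2-acetoxy-3-[(2S,3S)-3-{(E)-4-hydroxy-2-(propan-2-yl)but-1-en-1-yl}-2-methyloxiran-2-yl]propylidene}hept-2-ynedioate | OCC/C(C(C)C)=C\[C@@H]1O[C@@]1(C)C[C@@H](OC(C)=O)/C=C(/CCC#CC(=O)OC)C(=O)OC | intermediate
26 | dimethyl (Z)-6-{(R)-2-acetoxy-3-[(2S,3S)-2-methyl-3-{(E)-4-oxo-2-(propan-2-yl)but-1-en-1-yl}oxiran-2-yl]propylidene}hept-2-ynedioate | O=CC/C(C(C)C)=C\[C@@H]1O[C@@]1(C)C[C@@H](OC(C)=O)/C=C(/CCC#CC(=O)OC)C(=O)OC | intermediate
27 | dimethyl (3S,4S,6R,13R,1E,7Z,11Z)-6-acetoxy-3,4-epoxy-13-[(phenylsilyl)oxy]cembra-1,7,11-triene-19,20-dioate | COC(=O)/C1=C\[C@H](OC(C)=O)C[C@]2(C)O[C@H]2/C=C(/C(C)C)C[C@@H](O[SiH2]c3ccccc3)/C(C(=O)OC)=C/CC1 | intermediate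
28 | dimethyl (3S,4S,6R,13R,1E,7Z,11Z)-6-acetoxy-3,4-epoxy-13-hydroxycembra-1,7,11-triene-19,20-dioate | COC(=O)/C1=C\[C@H](OC(C)=O)C[C@]2(C)O[C@H]2/C=C(/C(C)C)C[C@@H](O)/C(C(=O)OC)=C/CC1 | intermediate
29 | dimethyl (3S,4S,6R,13R,1E,7Z,11Z)-6,13-diacetoxy-3,4-epoxycembra-1,7,11-triene-19,20-dioate (CNP0359666.2) | COC(=O)/C1=C\[C@H](OC(C)=O)C[C@]2(C)O[C@H]2/C=C(/C(C)C)C[C@@H](OC(C)=O)/C(C(=O)OC)=C/CC1 | target

**Step count and risks**

Total step count: 19. Longest linear sequence: 17 steps (5 → 29, steps 3–19); the phosphonate branch (steps 1–2) joins at step 15.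

Steps most likely to fail:

1. Step 18 (proposed new method). What may go wrong: 1,2-reduction of the aldehyde by the copper hydride; silylation or protonation of the allenolate before ring closure; base-induced conjugation of the skipped enal with opening of the vinyl oxirane; poor facial control at C13 or poor control of the C11=C12 geometry. The fallback uses known chemistry, sets out from 4 and 23 and returns at 28. Phosphonate 4 is hydrostannylated (Bu3SnH, Pd(PPh3)4 cat., THF, 0 °C; syn addition with tin at the α-carbon) to the (E)-α-stannyl enoate phosphonate F1 and iodinated (I2, CH2Cl2, 0 °C, retention) to the (E)-α-iodo enoate phosphonate F2. Olefination of 23 with F2 under the conditions of step 15 should give the iodo diester silyl ether F3, which is desilylated (HF·pyridine, pyridine) to the iodo alcohol F4 and oxidised (Dess–Martin periodinane, NaHCO3) to the iodo aldehyde F5. A Nozaki–Hiyama–Kishi macrocyclization (CrCl2, NiCl2 cat., DMSO–THF, 2 mM, with a chiral sulfonamide ligand on chromium to bias the Si face of the aldehyde) then forms the same C12–C13 bond from a geometrically defined alkenyl iodide and returns to 28.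

2. Step 10. What may go wrong: attack of the organolithium on the adjacent oxirane, or erosion of the alkene geometry when the carbinol substituent is an oxirane. The fallback moves the epoxidation behind the rearrangement, sets out from 10 and returns at 20. Allylic alcohol 10 is oxidised (MnO2, CH2Cl2) to the (E)-enal F6, the Grignard reagent 14 is added to give the dienol F7, and O-alkylation (KH, Bu3SnCH2I) gives the stannylmethyl ether F8. Rearrangement and silylation as in step 10, now with no oxirane present at the organolithium stage, should give the diene bis-silyl ether F9, and removal of the triethylsilyl group (HF·pyridine, pyridine) gives the homoallylic dienol F10. Its C3=C4 alkene is then epoxidised site- and face-selectively under direction by the C6 hydroxyl with a vanadium catalyst carrying a chiral bishydroxamic acid (VO(OiPr)3, ligand, cumene hydroperoxide, toluene), which returns to 20.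

3. Step 15. What may go wrong: conjugate addition of the phosphonate anion to the ynoate of a second reagent molecule, competing with olefination and consuming the reagent. The fallback installs the C20 ester after the olefination, sets out from 23 and 3 and returns at 24. Aldehyde 23 is olefinated with the ynoate-free phosphonate 3 (KN(SiMe3)2, 18-crown-6, THF, −78 °C) to the terminal-alkyne (Z)-enoate F11, and silver-catalysed carboxylation of the terminal alkyne (AgI cat., Cs2CO3, CO2 1 atm, DMF, then MeI) gives the methyl ynoate and returns to 24.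

**Further compounds**

F1 | step 18 | dimethyl (E)-6-[bis(2,2,2-trifluoroethoxy)phosphoryl]-2-(tributylstannyl)hept-2-enedioate | COC(=O)/C([Sn](CCCC)(CCCC)CCCC)=C\CCC(C(=O)OC)P(=O)(OCC(F)(F)F)OCC(F)(F)F
F2 | step 18 | dimethyl (E)-6-[bis(2,2,2-trifluoroethoxy)phosphoryl]-2-iodohept-2-enedioate | COC(=O)/C(I)=C\CCC(C(=O)OC)P(=O)(OCC(F)(F)F)OCC(F)(F)F
F3 | step 18 | dimethyl (2E,6Z)-6-{(R)-2-acetoxy-3-[(2S,3S)-3-{(E)-4-[(tert-butyldiphenylsilyl)oxy]-2-(propan-2-yl)but-1-en-1-yl}-2-methyloxiran-2-yl]propylidene}-2-iodohept-2-enedioate | CC(C)(C)[Si](c1ccccc1)(c1ccccc1)OCC/C(C(C)C)=C\[C@@H]2O[C@@]2(C)C[C@@H](OC(C)=O)/C=C(/CC/C=C(/I)C(=O)OC)C(=O)OC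
F4 | step 18 | dimethyl (2E,6Z)-6-{(R)-2-acetoxy-3-[(2S,3S)-3-{(E)-4-hydroxy-2-(propan-2-yl)but-1-en-1-yl}-2-methyloxiran-2-yl]propylidene}-2-iodohept-2-enedioate | OCC/C(C(C)C)=C\[C@@H]1O[C@@]1(C)C[C@@H](OC(C)=O)/C=C(/CC/C=C(/I)C(=O)OC)C(=O)OC
F5 | step 18 | dimethyl (2E,6Z)-6-{(R)-2-acetoxy-3-[(2S,3S)-2-methyl-3-{(E)-4-oxo-2-(propan-2-yl)but-1-en-1-yl}oxiran-2-yl]propylidene}-2-iodohept-2-enedioate | O=CC/C(C(C)C)=C\[C@@H]1O[C@@]1(C)C[C@@H](OC(C)=O)/C=C(/CC/C=C(/I)C(=O)OC)C(=O)OC
F6 | step 10 | (R,E)-6-[(4-methoxybenzyl)oxy]-3-methyl-5-[(triethylsilyl)oxy]hex-2-enal | O=C/C=C(\C)C[C@@H](O[Si](CC)(CC)CC)COCc1ccc(OC)cc1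
F7 | step 10 | (5E,8R)-9-[(4-methoxybenzyl)oxy]-2,6-dimethyl-3-methylidene-8-[(triethylsilyl)oxy]non-5-en-4-ol (both C4 epimers) | C=C(C(C)C)C(O)/C=C(\C)C[C@@H](O[Si](CC)(CC)CC)COCc1ccc(OC)cc1
F8 | step 10 | tributyl[({(5E,8R)-9-[(4-methoxybenzyl)oxy]-2,6-dimethyl-3-methylidene-8-[(triethylsilyl)oxy]non-5-en-4-yl}oxy)methyl]stannane | C=C(C(C)C)C(OC[Sn](CCCC)(CCCC)CCCC)/C=C(\C)C[C@@H](O[Si](CC)(CC)CC)COCc1ccc(OC)cc1
F9 | step 10 | tert-butyl{[(3E,5E,8R)-9-[(4-methoxybenzyl)oxy]-6-methyl-3-(propan-2-yl)-8-[(triethylsilyl)oxy]nona-3,5-dien-1-yl]oxy}diphenylsilane | CC(C)(C)[Si](c1ccccc1)(c1ccccc1)OCC/C(C(C)C)=C\C=C(/C)C[C@@H](O[Si](CC)(CC)CC)COCc2ccc(OC)cc2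
F10 | step 10 | (2R,4E,6E)-9-[(tert-butyldiphenylsilyl)oxy]-1-[(4-methoxybenzyl)oxy]-4-methyl-7-(propan-2-yl)nona-4,6-dien-2-ol | CC(C)(C)[Si](c1ccccc1)(c1ccccc1)OCC/C(C(C)C)=C\C=C(/C)C[C@@H](O)COCc2ccc(OC)cc2
F11 | step 15 | methyl (2Z,4R)-4-acetoxy-2-(but-3-yn-1-yl)-5-[(2S,3S)-3-{(E)-4-[(tert-butyldiphenylsilyl)oxy]-2-(propan-2-yl)but-1-en-1-yl}-2-methyloxiran-2-yl]pent-2-enoate | CC(C)(C)[Si](c1ccccc1)(c1ccccc1)OCC/C(C(C)C)=C\[C@@H]2O[C@@]2(C)C[C@@H](OC(C)=O)/C=C(/CCC#C)C(=O)OC
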